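Remark on the chemistry: the single stereocentre is read from the SMILES as (R). The side chain is numbered C1' (ketone carbon on C8), C2' (stereocentre) and C3' (isopropyl CH). Ring A is the benzenoid ring C4a–C8a and ring B the pyran-2-one.

## Analysis of the target

The target is a 7-methoxycoumarin (ring A fused to ring B) that carries at C8 the chain C1'(=O)–C2'H(O-acyl)–C3'H(CH3)2, with the C2' oxygen esterified by 3-methylbut-2-enoic (senecioic) acid. C2' is the only stereocentre and is (R); it is both α to the aryl ketone and the carbinol carbon of an ester, so its hydrogen is acidic and its oxygen substituent can migrate. C8 lies between O1 (through C8a) and the C7 methoxy group, so the C8–C1' bond is the most crowded bond of ring A and the aryl ketone is twisted out of conjugation. Ring B is a lactone and a Michael acceptor (C3=C4); the senecioate is a second conjugated ester that deconjugates easily; a free C2' hydroxy ketone would be open to epimerisation and α-ketol isomerisation. The feature the route exploits is the 1,2-pair C1'=O / C2'–O–acyl: an α-acyloxy ketone is the isomer of an enol ester epoxide (1-acyloxyoxirane) that carries the same acyl group on the C1' oxygen. The difficulty is control rather than size: acylating C8 and not C6, creating C2' as one enantiomer, and installing the senecioate without handling a free α-hydroxy ketone or exposing the stereocentre to base.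

## Retrosynthetic reasoning

**10 ⇒ 9.** The acyl C–O bond at the C2' oxygen is cut and the senecioyl group is returned to the C1' oxygen, closing the C1'–O–C2' oxirane of enol ester epoxide 9. Forward, a Brønsted-acid-catalysed 1,2-acyl shift must open the oxirane at C1', release the ketone and hand the acyl group to the C2' oxygen with retention at C2'. This cut is preferred to a plain ester disconnection because ketone, ester and stereocentre then come from one isomerisation, and the ester is never made by acylating a labile carbinol.

**9 ⇒ 8.** Both oxirane C–O bonds are cut to give the achiral (Z)-enol senecioate 8. Forward, an asymmetric dioxirane (Shi-type) epoxidation must select the electron-rich enol C1'=C2' bond over the two conjugated C=C bonds and choose one face. The gain is that the only stereocentre now comes from a catalyst-controlled reaction on a flat precursor.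

**8 ⇒ 5 + 6.** The enol O–acyl bond is cut. Ketone 5 is deprotonated to the Z-configured potassium enolate 7, which is acylated on oxygen by senecioyl chloride 6. The senecioyl group thus enters at an achiral stage, where enolate geometry is the only selectivity needed.

**5 ⇒ 4.** The O–CH3 bond is cut; forward, a routine methylation of the chelated phenol 4.

**4 ⇒ 3.** The crowded C8–C1' bond is cut and the isovaleryl group returned to the C7 oxygen of aryl ester 3. Forward, a Lewis-acid Fries rearrangement delivers the acyl group to C8, using the naphthol-like bond fixation of the coumarin (C7–C8 has the higher double-bond character). No organometallic reagent meets ring B.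

**3 ⇒ 1 + 2.** The aryl ester bond is cut to umbelliferone 1 and isovaleryl chloride 2, both commercial.

## Alternatives that were turned down

**Alternative 1:** (textbook) Cut the ester bond O(C2')–C(acyl) and the C8–C1' bond. Forward: iodine–magnesium exchange on 8-iodo-7-methoxy-2H-chromen-2-one A1, acylation of the aryl Grignard with the chiral-pool Weinreb amide (2R)-2-(tert-butyldimethylsilyloxy)-N-methoxy-N,3-dimethylbutanamide A2, desilylation to 8-[(2R)-2-hydroxy-3-methylbutanoyl]-7-methoxy-2H-chromen-2-one A3, and as key step esterification of A3 with 6. Turned down because: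
- the C8 arylmagnesium is flanked by two ortho oxygens and must attack an α-branched α-silyloxy amide, while its own molecule offers a lactone and a Michael acceptor, so self-condensation competes;
- A3 is the species in which C2' is most labile (enolisation, α-ketol shift);
- acylation with 6 under amine base runs partly through γ-deprotonation of the acid chloride, giving deconjugated ester, with base in contact with the stereocentre;
- A2 needs the unnatural D-series hydroxy acid and a protecting group, for about two more steps in which the stereocentre is carried throughout.

**Alternative 2:** Cut only C8–C1', with stereocentre and ester already in the migrating group. Forward key step: Lewis-acid Fries rearrangement of 2-oxo-2H-chromen-7-yl (2R)-3-methyl-2-[(3-methylbut-2-enoyl)oxy]butanoate A4, then O-methylation. Turned down because an acylium ion bearing an α-acyloxy group should lose CO to an oxygen-stabilised cation or collapse through neighbouring-group participation; ketene formation through the C2'–H would racemise; and the senecioate should not survive stoichiometric Lewis acid at 150 °C. The route is short, but every sensitive element meets the harshest step.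

**Alternative 3:** Cut the C1'–O and C2'–O bonds back to an alkene, starting from the commercial 8-prenylcoumarin osthole A5, which holds all skeletal carbons. Forward: isomerisation of the prenyl double bond into conjugation to 7-methoxy-8-[(1E)-3-methylbut-1-en-1-yl]-2H-chromen-2-one A6; Sharpless asymmetric dihydroxylation (key step) to 8-[(1R,2R)-1,2-dihydroxy-3-methylbutyl]-7-methoxy-2H-chromen-2-one A7; regioselective oxidation of the benzylic carbinol to A3; esterification as in alternative 1. Turned down because:
- the twisted aryl ring gives little conjugative driving force to move a trisubstituted double bond to a disubstituted position, so a mixture is expected;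
- the C1' stereocentre is made only to be destroyed;
- oxidation of the hindered benzylic hydroxyl next to a second hydroxyl competes with glycol cleavage;
- the route ends in A3 and the same esterification problem. The step count is similar, but three selectivity issues stay open.

Key step: step 6

## Route

Step 1
Reactants: 1 umbelliferone (7-hydroxy-2H-chromen-2-one); 2 3-methylbutanoyl chloride (isovaleryl chloride)
Product: 3 2-oxo-2H-chromen-7-yl 3-methylbutanoate
Conditions: Et3N, DMAP (cat.), THF, 0 °C to rt
Reagents that add atoms: none
Why: O-acylation of a phenol under nucleophilic catalysis; the phenolic oxygen is the only nucleophilic site and ring B is inert to amine base at this temperature.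

Step 2
Reactants: 3 2-oxo-2H-chromen-7-yl 3-methylbutanoate
Product: 4 7-hydroxy-8-(3-methylbutanoyl)-2H-chromen-2-one
Conditions: AlCl3 (3 equiv), neat melt, 150 °C; then ice/aq. HCl
Reagents that add atoms: none
Why: Fries rearrangement: AlCl3 ionises the aryl ester and the acyl group returns to an ortho carbon; C8 should be preferred over C6 because the C7–C8 bond has the higher double-bond character (as at C1 of 2-naphthol) and the chelated ortho-hydroxy ketone is the thermodynamic sink; the isovaleryl cation has no stabilised cation to reach by loss of CO, so the chain should arrive intact.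

Step 3
Reactants: 4 7-hydroxy-8-(3-methylbutanoyl)-2H-chromen-2-one
Product: 5 7-methoxy-8-(3-methylbutanoyl)-2H-chromen-2-one
Conditions: MeI, K2CO3, acetone, reflux
Reagents that add atoms: iodomethane, CI
Why: Williamson methylation of the chelated phenol; K2CO3 in dry acetone is too weak to deprotonate the ketone α-CH2 or to open ring B.

Step 4
Reactants: 5 7-methoxy-8-(3-methylbutanoyl)-2H-chromen-2-one; 6 3-methylbut-2-enoyl chloride (senecioyl chloride)
Product: 8 (1Z)-1-(7-methoxy-2-oxo-2H-chromen-8-yl)-3-methylbut-1-en-1-yl 3-methylbut-2-enoate, via potassium Z-enolate 7 (not isolated)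
Conditions: KN(SiMe3)2 (1.0 equiv), THF, −78 °C; then 6, −78 to −40 °C
Reagents that add atoms: none
Why: Kinetic deprotonation of an aryl alkyl ketone by a hindered amide should give the Z(O)-enolate (aryl trans to isopropyl, avoiding allylic 1,3-strain), and the hindered potassium enolate is acylated on oxygen by the acid chloride with retention of geometry; at −78 °C direct acyl substitution should outrun γ-deprotonation of 6, and the base is non-nucleophilic toward ring B.

Step 5
Reactants: 8 (1Z)-1-(7-methoxy-2-oxo-2H-chromen-8-yl)-3-methylbut-1-en-1-yl 3-methylbut-2-enoate
Product: 9 (2S,3R)-2-(7-methoxy-2-oxo-2H-chromen-8-yl)-3-(propan-2-yl)oxiran-2-yl 3-methylbut-2-enoate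
Conditions: D-fructose-derived Shi ketone (1,2:4,5-di-O-isopropylidene-β-D-erythro-hexo-2,3-diulo-2,6-pyranose, 30 mol%), Oxone (2KHSO5·KHSO4·K2SO4), K2CO3, n-Bu4NHSO4 (cat.), MeCN/CH2(OMe)2, aq. Na2B4O7–Na2EDTA buffer, 0 °C; neutral work-up, Et3N-deactivated silica
Reagents that add atoms: potassium peroxymonosulfate (active component of Oxone), [K+].[O-]S(=O)(=O)OO
Why: Shi epoxidation of a trisubstituted enol ester: the electrophilic chiral dioxirane should take the electron-rich enol C1'=C2' bond and leave the conjugated senecioate and C3=C4 bonds; in the spiro transition state the trans-disposed aryl and isopropyl groups should direct oxygen to the face that gives (R,R)-epoxides from trans-aryl alkenes, here the (2S,3R)-oxirane, so that C3 of the oxirane (the future C2') receives its final configuration.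

Step 6
Reactants: 9 (2S,3R)-2-(7-methoxy-2-oxo-2H-chromen-8-yl)-3-(propan-2-yl)oxiran-2-yl 3-methylbut-2-enoate
Product: 10 (2R)-1-(7-methoxy-2-oxo-2H-chromen-8-yl)-3-methyl-1-oxobutan-2-yl 3-methylbut-2-enoate
Conditions: TsOH (anhydrous, 10 mol%), MeNO2, 0 °C to rt
Reagents that add atoms: none
Why: Acid-catalysed rearrangement of an enol ester epoxide to an α-acyloxy ketone, a known stereospecific reaction type. Protonation of the oxirane oxygen is followed by heterolysis of the C1'–O bond to a cation at C1' that is stabilised by the acyloxy oxygen and the aryl group. The freed C2' hydroxyl adds to the senecioyl carbonyl through a five-membered (5-exo-trig) dioxolane-type tetrahedral intermediate, whose collapse breaks the acyl–O(C1') bond, releases the C1' ketone and leaves the senecioate on the C2' oxygen. No ring is closed in the product; only the oxirane is opened. The C2'–O bond is never broken, so the configuration set in step 5 is retained and C2' should emerge as (R). The selectivity needed is ionisation at C1' (retention) over the concerted 1,2-acyloxy shift with inversion at C2'; the strong Brønsted acid, the doubly stabilised C1' cation and the isopropyl group that shields C2' from backside attack should secure it. The conjugated ester and ring B are inert to catalytic TsOH, and the anhydrous medium prevents hydrolytic loss of the acyl group from the cation. In one isomerisation the step therefore creates the ketone and the C2' ester and delivers the stereocentre, with no free α-hydroxy ketone present at any time.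

## Compound list

1 | umbelliferone (7-hydroxy-2H-chromen-2-one) | Oc1ccc2ccc(=O)oc2c1 | starting material
2 | 3-methylbutanoyl chloride (isovaleryl chloride) | CC(C)CC(Cl)=O | starting material
3 | 2-oxo-2H-chromen-7-yl 3-methylbutanoate | CC(C)CC(=O)Oc1ccc2ccc(=O)oc2c1 | intermediate
4 | 7-hydroxy-8-(3-methylbutanoyl)-2H-chromen-2-one | CC(C)CC(=O)c1c(O)ccc2ccc(=O)oc12 | intermediate
5 | 7-methoxy-8-(3-methylbutanoyl)-2H-chromen-2-one | COc1ccc2ccc(=O)oc2c1C(=O)CC(C)C | intermediate
6 | 3-methylbut-2-enoyl chloride (senecioyl chloride) | CC(C)=CC(Cl)=O | starting material
7 | potassium (1Z)-1-(7-methoxy-2-oxo-2H-chromen-8-yl)-3-methylbut-1-en-1-olate | COc1ccc2ccc(=O)oc2c1/C([O-])=C/C(C)C.[K+] | intermediate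
8 | (1Z)-1-(7-methoxy-2-oxo-2H-chromen-8-yl)-3-methylbut-1-en-1-yl 3-methylbut-2-enoate | COc1ccc2ccc(=O)oc2c1/C(OC(=O)C=C(C)C)=C/C(C)C | intermediate
9 | (2S,3R)-2-(7-methoxy-2-oxo-2H-chromen-8-yl)-3-(propan-2-yl)oxiran-2-yl 3-methylbut-2-enoate | COc1ccc2ccc(=O)oc2c1[C@@]3(OC(=O)C=C(C)C)O[C@@H]3C(C)C | intermediate
10 | (2R)-1-(7-methoxy-2-oxo-2H-chromen-8-yl)-3-methyl-1-oxobutan-2-yl 3-methylbut-2-enoate (CNP0295407.1) | COc1ccc2ccc(=O)oc2c1C(=O)[C@H](OC(=O)C=C(C)C)C(C)C | target

## Step count and risk

Total step count: 6. Longest linear sequence: 6 steps (1 → 3 → 4 → 5 → 8 → 9 → 10).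

**Step 6 (key step).** The concerted 1,2-acyloxy shift with inversion at C2' may leak in and erode the enantiomeric purity. Adventitious water may also intercept the C1' cation, with loss of the acyl group. Fallback, from 9 back to 10: the acyl shift is given up and the ester is removed on purpose by brief methanolysis (K2CO3 cat., MeOH, −20 °C, pH 7 quench). The 2-oxido-oxirane collapses with the C2'–O bond intact to give 8-[(2R)-2-hydroxy-3-methylbutanoyl]-7-methoxy-2H-chromen-2-one F1. F1 is then esterified at once with 3-methylbut-2-enoic acid under Steglich conditions (DCC, DMAP cat., CH2Cl2, 0 °C) to give 10.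

**Step 5.** Facial discrimination in the oxygen transfer may be poor, because the twisted di-ortho-substituted aryl group and the isopropyl group both act as bulky substituents. Slow epoxidation would also allow saponification of the enol ester by the carbonate buffer, and the aryl-substituted oxirane may rearrange prematurely on work-up. If the facial sense proved opposite to the model, the enantiomeric ketone catalyst would be used. Fallback, from 8 back to 10, moves the stereocontrol from the epoxidation to a stereoconvergent rearrangement. Dimethyldioxirane (acetone, 0 °C) gives the racemic epoxide, that is 9 together with its enantiomer (2R,3S)-2-(7-methoxy-2-oxo-2H-chromen-8-yl)-3-(propan-2-yl)oxiran-2-yl 3-methylbut-2-enoate F2. A chiral Lewis acid made from BINOL and Ti(OiPr)4 (2:1, 5 mol%, Et2O, 0 °C) is then applied, with the BINOL antipode chosen so that F2 is the fast-reacting enantiomer. F2 rearranges by the concerted acyloxy shift with inversion to 10, while 9 is left. Anhydrous TsOH then converts the remaining 9 with retention, so both enantiomers converge on 10.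

**Step 4.** Possible failures are C-acylation of the enolate, incomplete Z-selectivity (the E isomer would deliver the opposite C2' configuration after step 5), γ-deprotonation of 6 leading to a deconjugated ester, and conjugate addition of the enolate to C4 of a second coumarin. Fallback, from 5 back to 8, avoids the free metal enolate. Soft enolisation (Me3SiOTf, Et3N, CH2Cl2, 0 °C) gives 7-methoxy-8-[(1Z)-3-methyl-1-(trimethylsilyloxy)but-1-en-1-yl]-2H-chromen-2-one F3, which can be freed of its geometric isomer. A fluoride-catalysed silyl-to-acyl exchange on oxygen with 3-methylbut-2-enoyl fluoride (n-Bu4NF cat., THF, 0 °C) then gives 8.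

**Step 2.** The acyl group may migrate to C6, the ester may be cleaved back to 1, and ring B may degrade in the melt. Fallback, from 1 back to 5, forms the C8–C1' bond by formylation and carbonyl addition instead of acyl migration:
- Duff formylation (hexamethylenetetramine, CF3CO2H, reflux; aq. acid) gives 7-hydroxy-2-oxo-2H-chromene-8-carbaldehyde F4.
- Methylation (MeI, K2CO3, acetone) gives 7-methoxy-2-oxo-2H-chromene-8-carbaldehyde F5.
- Addition of i-BuMgBr to the aldehyde (THF, −78 °C) gives racemic 8-(1-hydroxy-3-methylbutyl)-7-methoxy-2H-chromen-2-one F6.
- Dess–Martin oxidation (CH2Cl2, rt) gives 5.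

## Further compounds

F1 | step 6 | 8-[(2R)-2-hydroxy-3-methylbutanoyl]-7-methoxy-2H-chromen-2-one | COc1ccc2ccc(=O)oc2c1C(=O)[C@H](O)C(C)C
F2 | step 5 | (2R,3S)-2-(7-methoxy-2-oxo-2H-chromen-8-yl)-3-(propan-2-yl)oxiran-2-yl 3-methylbut-2-enoate | COc1ccc2ccc(=O)oc2c1[C@]3(OC(=O)C=C(C)C)O[C@H]3C(C)C
F3 | step 4 | 7-methoxy-8-[(1Z)-3-methyl-1-(trimethylsilyloxy)but-1-en-1-yl]-2H-chromen-2-one | COc1ccc2ccc(=O)oc2c1/C(O[Si](C)(C)C)=C/C(C)C
F4 | step 2 | 7-hydroxy-2-oxo-2H-chromene-8-carbaldehyde | O=Cc1c(O)ccc2ccc(=O)oc12
F5 | step 2 | 7-methoxy-2-oxo-2H-chromene-8-carbaldehyde | COc1ccc2ccc(=O)oc2c1C=O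
F6 | step 2 | 8-(1-hydroxy-3-methylbutyl)-7-methoxy-2H-chromen-2-one (racemic) | COc1ccc2ccc(=O)oc2c1C(O)CC(C)C
A1 | alternative 1 | 8-iodo-7-methoxy-2H-chromen-2-one | COc1ccc2ccc(=O)oc2c1I
A2 | alternative 1 | (2R)-2-(tert-butyldimethylsilyloxy)-N-methoxy-N,3-dimethylbutanamide | CC(C)[C@@H](O[Si](C)(C)C(C)(C)C)C(=O)N(C)OC
A3 | alternative 1 | 8-[(2R)-2-hydroxy-3-methylbutanoyl]-7-methoxy-2H-chromen-2-one | COc1ccc2ccc(=O)oc2c1C(=O)[C@H](O)C(C)C
A4 | alternative 2 | 2-oxo-2H-chromen-7-yl (2R)-3-methyl-2-[(3-methylbut-2-enoyl)oxy]butanoate | CC(C)[C@@H](OC(=O)C=C(C)C)C(=O)Oc1ccc2ccc(=O)oc2c1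
A5 | alternative 3 | osthole (7-methoxy-8-(3-methylbut-2-en-1-yl)-2H-chromen-2-one) | COc1ccc2ccc(=O)oc2c1CC=C(C)C
A6 | alternative 3 | 7-methoxy-8-[(1E)-3-methylbut-1-en-1-yl]-2H-chromen-2-one | COc1ccc2ccc(=O)oc2c1/C=C/C(C)C
A7 | alternative 3 | 8-[(1R,2R)-1,2-dihydroxy-3-methylbutyl]-7-methoxy-2H-chromen-2-one | COc1ccc2ccc(=O)oc2c1[C@@H](O)[C@H](O)C(C)C
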